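Ring A of the flavone is cut at C7–C8 and C4a–C5. This leaves a 2-aryl-3-methoxy-4-pyranone whose CH2OCH3 group is already C8 with its oxygen: ring C, the 3-oxygen and C8 on C8a are the carbon–oxygen skeleton of kojic acid. In one flask the lithiated CH2OCH3 group is acylated by methyl 3,3-dimethoxypropanoate (C7–C8), and acid then closes the acetal carbon C5 onto the nucleophilic C4a and aromatises. The 7-hydroxy-8-methoxy pattern results directly. The precursor is a 6-(methoxymethyl)pyranone carrying benzyl-protected ring B at C2, made by Suzuki coupling of brominated, methylated kojic acid.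

Key step: step 7

Remark: flavone numbering is used (ring C: O1, C2, C3, C4; ring A: C4a to C8a; ring B: C1' to C6'). The halogen handle on the pyranone is taken as bromide. Intermediate 10 forms as a racemate, and its only stereocentre disappears on aromatisation. The target has no stereocentre.

Step 1
Reactants: 1 kojic acid
Product: 2 2-bromo-3-hydroxy-6-(hydroxymethyl)-4H-pyran-4-one
Conditions: NBS, DMF, 0 °C → rt, dark
Reagents that add atoms: N-bromosuccinimide, O=C1CCC(=O)N1Br
Why: Electrophilic bromination of an enol, in which the 5-hydroxyl of kojic acid activates only the adjacent ring carbon C6, the position that becomes C2 of the flavone.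

Step 2
Reactants: 2 2-bromo-3-hydroxy-6-(hydroxymethyl)-4H-pyran-4-one
Product: 3 2-bromo-3-methoxy-6-(methoxymethyl)-4H-pyran-4-one
Conditions: Ag2O, MeI, DMF, rt, dark
Reagents that add atoms: iodomethane, CI
Why: Purdie–Kuhn methylation should etherify both the acidic enol hydroxyl and the primary alcohol under near-neutral conditions, so that no free alkoxide is present to displace the activated vinylic bromide.

Step 3
Reactants: 4 3,4-dimethoxyphenol
Product: 5 4-(benzyloxy)-1,2-dimethoxybenzene
Conditions: BnBr, K2CO3, DMF, rt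
Reagents that add atoms: benzyl bromide, BrCc1ccccc1
Why: Williamson etherification of a phenoxide with a reactive benzylic halide.

Step 4
Reactants: 5 4-(benzyloxy)-1,2-dimethoxybenzene
Product: 6 1-(benzyloxy)-2-bromo-4,5-dimethoxybenzene
Conditions: NBS, MeCN, 0 °C → rt
Reagents that add atoms: N-bromosuccinimide, O=C1CCC(=O)N1Br
Why: Electrophilic aromatic bromination should go to the carbon ortho to the benzyloxy group and para to a methoxy group, the most activated open position, since the carbon between two alkoxy groups is hindered.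

Step 5
Reactants: 6 1-(benzyloxy)-2-bromo-4,5-dimethoxybenzene
Product: 7 [2-(benzyloxy)-4,5-dimethoxyphenyl]boronic acid
Conditions: n-BuLi, THF, −78 °C; B(OiPr)3, −78 °C → rt; dilute aq HCl, 0 °C
Reagents that add atoms: triisopropyl borate, CC(C)OB(OC(C)C)OC(C)C; water, O
Why: Bromine–lithium exchange at −78 °C outruns benzylic deprotonation, and trapping of the aryllithium with a borate ester followed by hydrolysis is the standard route to an arylboronic acid.

Step 6
Reactants: 3 2-bromo-3-methoxy-6-(methoxymethyl)-4H-pyran-4-one; 7 [2-(benzyloxy)-4,5-dimethoxyphenyl]boronic acid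
Product: 8 2-[2-(benzyloxy)-4,5-dimethoxyphenyl]-3-methoxy-6-(methoxymethyl)-4H-pyran-4-one
Conditions: Pd(OAc)2 (cat.), SPhos, K3PO4, toluene–H2O, 80 °C
Reagents that add atoms: none
Why: Suzuki–Miyaura coupling, in which the C–Br bond of 3 behaves as a vinylogous acyl bromide towards zerovalent palladium and the bulky electron-rich phosphine should speed transmetalation of the ortho-substituted boronic acid ahead of protodeboronation.

Step 7
Reactants: 8 2-[2-(benzyloxy)-4,5-dimethoxyphenyl]-3-methoxy-6-(methoxymethyl)-4H-pyran-4-one; 9 methyl 3,3-dimethoxypropanoate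
Product: 11 2-[2-(benzyloxy)-4,5-dimethoxyphenyl]-7-hydroxy-3,8-dimethoxy-4H-chromen-4-one, via keto acetal 10 (not isolated)
Conditions: LiN(SiMe3)2 (2.2 equiv), THF, −78 °C; 9 (1.5 equiv), −78 → −20 °C; then CF3CO2H (excess), CH2Cl2, 0 °C → rt, same flask
Reagents that add atoms: none
Why: Proposed new method: LiN(SiMe3)2 should deprotonate the CH2OCH3 group of 8, the only site made vinylogously acidic by the C4 carbonyl now that C2 carries ring B, and the dienolate is C-acylated at its exocyclic carbon by ester 9 (Claisen condensation, C7–C8), the second equivalent of base holding the more acidic keto acetal 10 as its enolate. CF3CO2H then ionises the acetal to an oxocarbenium ion at C5, which is captured by C4a, the α-carbon of the vinylogous ester O1–C8a=C4a–C4=O, in a 6-(enolendo)-exo-trig closure (C4a–C5) that forms ring A. Loss of the second methanol across C5–C6 and enolisation of the C7 ketone towards C8 give the aromatic 7-hydroxy-8-methoxy ring with no change of oxidation level; the stereocentre of 10 at C8 is racemic and is erased here, so no stereocontrol is needed. The closest known reactions are the lateral lithiation–acylation of 2-alkyl-4-pyranones and the acid-mediated (3+3) cycloaromatisation of keto acetals to phenols, which have not been joined in one flask on an alkoxymethyl pyranone. The step needs acylation at C8 rather than at C4a or oxygen, which follows the known γ-selectivity of pyranone dienolates, and closure at C4a only, which is enforced because C4a is the one nucleophilic carbon within reach of a six-membered transition state. The benzyl and methyl ethers should tolerate CF3CO2H in CH2Cl2 at or below room temperature.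

Step 8
Reactants: 11 2-[2-(benzyloxy)-4,5-dimethoxyphenyl]-7-hydroxy-3,8-dimethoxy-4H-chromen-4-one
Product: 12 2-[2-(benzyloxy)-4,5-dimethoxyphenyl]-3,7,8-trimethoxy-4H-chromen-4-one
Conditions: MeI, K2CO3, acetone, reflux
Reagents that add atoms: iodomethane, CI
Why: Williamson methylation of the only free hydroxyl, the 7-phenol, which is acidified as a vinylogous acid by the C4 carbonyl.

Step 9
Reactants: 12 2-[2-(benzyloxy)-4,5-dimethoxyphenyl]-3,7,8-trimethoxy-4H-chromen-4-one
Product: 13 2-(2-hydroxy-4,5-dimethoxyphenyl)-3,7,8-trimethoxy-4H-chromen-4-one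
Conditions: H2 (1 atm), 10% Pd/C, EtOAc, rt
Reagents that add atoms: none
Why: Catalytic hydrogenolysis should cleave the benzyl aryl ether, while the methyl ethers and the tetrasubstituted C2=C3 bond of the chromone are inert under these conditions.

Compound list
1 | kojic acid, 5-hydroxy-2-(hydroxymethyl)-4H-pyran-4-one | OCc1cc(=O)c(O)co1 | starting material
2 | 2-bromo-3-hydroxy-6-(hydroxymethyl)-4H-pyran-4-one | OCc1cc(=O)c(O)c(Br)o1 | intermediate
3 | 2-bromo-3-methoxy-6-(methoxymethyl)-4H-pyran-4-one | COCc1cc(=O)c(OC)c(Br)o1 | intermediate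
4 | 3,4-dimethoxyphenol | COc1ccc(O)cc1OC | starting material
5 | 4-(benzyloxy)-1,2-dimethoxybenzene | COc1ccc(OCc2ccccc2)cc1OC | intermediate
6 | 1-(benzyloxy)-2-bromo-4,5-dimethoxybenzene | COc1cc(Br)c(OCc2ccccc2)cc1OC | intermediate
7 | [2-(benzyloxy)-4,5-dimethoxyphenyl]boronic acid | COc1cc(OCc2ccccc2)c(B(O)O)cc1OC | intermediate
8 | 2-[2-(benzyloxy)-4,5-dimethoxyphenyl]-3-methoxy-6-(methoxymethyl)-4H-pyran-4-one | COCc1cc(=O)c(OC)c(-c2cc(OC)c(OC)cc2OCc2ccccc2)o1 | intermediate
9 | methyl 3,3-dimethoxypropanoate | COC(=O)CC(OC)OC | starting material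
10 | keto acetal, 1-{6-[2-(benzyloxy)-4,5-dimethoxyphenyl]-5-methoxy-4-oxo-4H-pyran-2-yl}-1,4,4-trimethoxybutan-2-one (racemic, not isolated) | COC(CC(=O)C(OC)c1cc(=O)c(OC)c(-c2cc(OC)c(OC)cc2OCc2ccccc2)o1)OC | intermediate
11 | 2-[2-(benzyloxy)-4,5-dimethoxyphenyl]-7-hydroxy-3,8-dimethoxy-4H-chromen-4-one | COc1cc(OCc2ccccc2)c(-c2oc3c(OC)c(O)ccc3c(=O)c2OC)cc1OC | intermediate
12 | 2-[2-(benzyloxy)-4,5-dimethoxyphenyl]-3,7,8-trimethoxy-4H-chromen-4-one | COc1cc(OCc2ccccc2)c(-c2oc3c(OC)c(OC)ccc3c(=O)c2OC)cc1OC | intermediate
13 | 2-(2-hydroxy-4,5-dimethoxyphenyl)-3,7,8-trimethoxy-4H-chromen-4-one | COc1cc(O)c(-c2oc3c(OC)c(OC)ccc3c(=O)c2OC)cc1OC | target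

Total step count: 9. Longest linear sequence: 7 steps (steps 3, 4, 5, 6, 7, 8, 9 from 3,4-dimethoxyphenol); the pyranone branch (steps 1 and 2) joins at step 6.

Steps most likely to fail

Step 7. Proton transfer from ester 9 to the pyranone anion, followed by β-elimination of methoxide, may outrun acylation. The acid stage may stall at an open-chain enol ether that oligomerises instead of closing onto C4a, and the benzyl ether may be partly lost in acid. The fallback builds the chromone by classical flavonol chemistry and takes ring A from a purchased acetophenone. It sets out from bromide 6. Bromine–lithium exchange (n-BuLi, THF, −78 °C) and a DMF quench should give 2-(benzyloxy)-4,5-dimethoxybenzaldehyde F1. Claisen–Schmidt condensation with commercial 1-(2-hydroxy-3,4-dimethoxyphenyl)ethanone (CC(=O)c1ccc(OC)c(OC)c1O; KOH, EtOH, rt) should give (E)-3-[2-(benzyloxy)-4,5-dimethoxyphenyl]-1-(2-hydroxy-3,4-dimethoxyphenyl)prop-2-en-1-one F2. Algar–Flynn–Oyamada oxidation (H2O2, NaOH, MeOH, 0 °C → rt) should give 2-[2-(benzyloxy)-4,5-dimethoxyphenyl]-3-hydroxy-7,8-dimethoxy-4H-chromen-4-one F3. Methylation of the 3-hydroxyl (MeI, K2CO3, acetone, reflux) comes back to the route at 12.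

Step 2. Etherification of the primary alcohol may stay incomplete, or the activated vinylic bromide may be displaced during alkylation. The fallback makes the side-chain ether by substitution before the halogen is introduced, and sets out from kojic acid 1. SOCl2 (CH2Cl2, rt) should give 2-(chloromethyl)-5-hydroxy-4H-pyran-4-one F4. Methanolysis of the allylic-type chloride (NaOMe, MeOH, reflux, then neutralisation) should give 5-hydroxy-2-(methoxymethyl)-4H-pyran-4-one F5. Enol bromination (NBS, DMF, 0 °C → rt) should give 2-bromo-3-hydroxy-6-(methoxymethyl)-4H-pyran-4-one F6. Methylation of the enol hydroxyl alone (MeI, K2CO3, acetone, reflux) comes back to the route at 3.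

Step 6. Protodeboronation of the electron-rich ortho-alkoxy boronic acid may outrun transmetalation, and the aqueous base may open the pyranone ring. The fallback is a base-free Negishi coupling that sets out from bromide 6. Bromine–lithium exchange (n-BuLi, THF, −78 °C) and transmetalation with ZnCl2 should give [2-(benzyloxy)-4,5-dimethoxyphenyl]zinc chloride F7. Coupling with bromopyranone 3 under Pd(PPh3)4 (zerovalent palladium, THF, 50 °C) comes back to the route at 8.

Further compounds
F1 | step 7 | 2-(benzyloxy)-4,5-dimethoxybenzaldehyde | COc1cc(OCc2ccccc2)c(C=O)cc1OC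
F2 | step 7 | (E)-3-[2-(benzyloxy)-4,5-dimethoxyphenyl]-1-(2-hydroxy-3,4-dimethoxyphenyl)prop-2-en-1-one | COc1ccc(C(=O)/C=C/c2cc(OC)c(OC)cc2OCc2ccccc2)c(O)c1OC
F3 | step 7 | 2-[2-(benzyloxy)-4,5-dimethoxyphenyl]-3-hydroxy-7,8-dimethoxy-4H-chromen-4-one | COc1cc(OCc2ccccc2)c(-c2oc3c(OC)c(OC)ccc3c(=O)c2O)cc1OC
F4 | step 2 | 2-(chloromethyl)-5-hydroxy-4H-pyran-4-one | ClCc1cc(=O)c(O)co1
F5 | step 2 | 5-hydroxy-2-(methoxymethyl)-4H-pyran-4-one | COCc1cc(=O)c(O)co1
F6 | step 2 | 2-bromo-3-hydroxy-6-(methoxymethyl)-4H-pyran-4-one | COCc1cc(=O)c(O)c(Br)o1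
F7 | step 6 | [2-(benzyloxy)-4,5-dimethoxyphenyl]zinc chloride | COc1cc(OCc2ccccc2)c([Zn]Cl)cc1OC
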